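No macrocyclisation is used. Target atoms C9–C10(Me)=C1–C2–C3–C4(Me)=C5–C6 are the carbons of 1,5-dimethylcycloocta-1,5-diene, whose ring-cis alkenes supply both Z alkenes; C7 and C8 are then inserted into the C6–C9 bond. The precursor is a cis-fused 1-silyloxybicyclo[6.2.0]decadienone, i.e. a cyclobutanone (C6, C9, C8, C7) sharing C6–C9 with the eight-membered ring. Fluoride liberates the C6 alkoxide, and retro-aldol rupture of the shared bond converts the bicycle into the monocyclic ten-membered C6/C8 dione in a single operation. Ketoreductase reduction and an Evans–Tishchenko reaction then set C7, C8 and C6 and deliver the vanillate to O8.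

Key step: step 5

Remarks on the chemistry (assumptions):
- Locants C1–C10 of the target ring are used for every intermediate: C6 carbinol, C7 isopropyl, C8 ester carbon, C9 methylene, C10(Me)=C1, C2, C3, C4(Me)=C5.
- Diene 1 is assumed to be used as the pure 1,5-isomer; technical material containing the 1,6-dimethyl isomer is fractionated first.
- 2-Chloro-3-methylbutanoyl chloride 5 is taken as a catalogue reagent (racemic).
- Compounds 2–10 are achiral or racemic; 7–9 are drawn with relative configuration only.
- Triethylsilyl is chosen for the enol ether so that the tertiary silyl ether survives the ketene step, the acidic zinc step and chromatography, yet still falls to fluoride.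
- The ketoreductase in step 6 is an enzyme to be identified by panel screening.
- C7 is labelled R in 11 and S in 15 and 16 only because the priority of C6 changes when its carbonyl is reduced; the centre itself is not touched after step 6.

Step 1
Reactants: 1 (1Z,5Z)-1,5-dimethylcycloocta-1,5-diene
Product: 2 (2Z,6Z)-3,7-dimethylcycloocta-2,6-dien-1-one (carbonyl carbon = C6)
Conditions: Rh2(cap)4 (dirhodium tetracaprolactamate, 1 mol%), tBuOOH (70% aq., 2.5 equiv, slow addition), K2CO3, CH2Cl2, 20 °C; stopped near half conversion, unreacted diene recovered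
Reagents that add atoms: tert-butyl hydroperoxide, CC(C)(C)OO
Why: Radical allylic C–H oxidation (allylic peroxidation, then collapse of the peroxide to the enone): the tert-butylperoxyl radical should abstract hydrogen from the CH2 flanking the CH terminus of a trisubstituted alkene, because this gives the more substituted allyl radical and oxygen is delivered to its secondary end (the preference that turns 5-ene steroids into 7-ketones); the two such CH2 groups of 1 are symmetry-equivalent, and partial conversion limits attack on the second alkene.

Step 2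
Reactants: 2 (2Z,6Z)-3,7-dimethylcycloocta-2,6-dien-1-one
Product: 4 triethyl[(3,7-dimethylcycloocta-1,3,7-trien-1-yl)oxy]silane (enol double bond C6=C9; all ring alkenes cis), via lithium dienolate 3 (not isolated)
Conditions: LiN(iPr)2 (1.1 equiv), THF, −78 °C; then Et3SiCl, Et3N, −78 → 0 °C; pentane, filtration through basic alumina, used at once
Reagents that add atoms: chlorotriethylsilane, CC[Si](CC)(CC)Cl
Why: Kinetic enolate formation and O-silylation: the amide base should remove the alpha-prime proton at C9 (also allylic to C10=C1) faster than a gamma proton of the enone, and the ring allows only the cis enol double bond.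

Step 3
Reactants: 4 triethyl[(3,7-dimethylcycloocta-1,3,7-trien-1-yl)oxy]silane; 5 2-chloro-3-methylbutanoyl chloride (racemic)
Product: 7 cis-fused 7-chloro-7-isopropyl-6-(triethylsilyloxy) cyclobutanone adduct (bicyclo[6.2.0]deca-2,6-dien-9-one; racemic; C7 epimers), via chloro(isopropyl)ketene 6 (not isolated)
Conditions: Et3N (2 equiv), pentane, acid chloride added over 6 h, 20–25 °C, dark; filtration; Et3N-deactivated silica
Reagents that add atoms: none
Why: Ketene–silyl enol ether [2+2] cycloaddition: dehydrochlorination of 5 gives the electrophilic chloroketene 6, whose carbonyl carbon (C8) should bond to the enol ether beta-carbon C9 while its substituted carbon (C7) closes onto the oxocarbenium carbon C6, placing the siloxy group beta to the ketone; addition to a ring-cis enol ether can only give the cis ring fusion, the tub shape of the triene twists C10=C1 out of conjugation so that C9 rather than the vinylogous C1 is expected to be the nucleophilic site, and the C7 configuration is of no consequence because chlorine is removed next.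

Step 4
Reactants: 7 cis-fused 7-chloro-7-isopropyl-6-(triethylsilyloxy) cyclobutanone adduct
Product: 8 cis-fused 7-isopropyl-6-(triethylsilyloxy)bicyclo[6.2.0]deca-2,6-dien-9-one bearing the C4 and C10 methyls (racemic; C8 ketone; isopropyl drawn cis to the siloxy group and the C9 hydrogen)
Conditions: Zn dust, AcOH, iPrOH–H2O, 0 → 20 °C
Reagents that add atoms: none
Why: Zinc reduction of an alpha-chloro ketone: two-electron cleavage of the activated tertiary C7–Cl bond and C-protonation by AcOH should give the C7–H compound, the hindered triethylsilyl ether should survive the brief cold exposure to acid, and either C7 epimer serves because C7 becomes the epimerisable dione carbon in step 5.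

Step 5
Reactants: 8 cis-fused 7-isopropyl-6-(triethylsilyloxy)bicyclo[6.2.0]decadienone
Product: 10 (4Z,8Z)-5,9-dimethyl-2-(propan-2-yl)cyclodeca-4,8-diene-1,3-dione (C6 and C8 ketones; racemic at C7), via tetrabutylammonium cyclobutanolate 9 (not isolated)
Conditions: Bu4NF (1.1 equiv), AcOH (1.1 equiv), THF, −40 → 0 °C; pH 7 phosphate quench; used promptly
Reagents that add atoms: none
Why: Fluoride cleaves the Si–O bond and the C6 alkoxide 9 undergoes retro-aldol fragmentation of the strained beta-oxido cyclobutanone: the C6–C9 sigma bond breaks as C6=O forms, the electron pair passes into the C8 carbonyl as an enolate, and AcOH protonates it at C9. The closest known reaction type is the two-carbon ring expansion of cycloalkanone silyl enol ethers through ketene adducts, which open to cycloalkane-1,3-diones once dehalogenated. The one ring formed, the ten-membered carbocycle, arises by cleaving the bond common to the four- and eight-membered rings and not by a bond-forming closure, so neither high dilution nor an entropic penalty is involved. No stereocentre is created: C6 and C9 lose theirs, C7 becomes the epimerising carbon between two ketones, and both alkenes are untouched and stay Z. The selectivity required is cleavage of C6–C9 over C6–C7; the substrate should secure it because the electron pair left on C9 is delocalised into the C8 carbonyl and on into C10=C1 (a dienolate), whereas an anion at C7 would be a hindered isopropyl-substituted enolate carbon with no chlorine left to stabilise it. Buffering with AcOH at low temperature should give kinetic alpha-protonation at C9 and keep C10=C1 out of conjugation.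

Step 6
Reactants: 10 (4Z,8Z)-5,9-dimethyl-2-(propan-2-yl)cyclodeca-4,8-diene-1,3-dione
Product: 11 (2Z,6Z,9R,10R)-9-hydroxy-3,7-dimethyl-10-(propan-2-yl)cyclodeca-2,6-dien-1-one (7R,8R in target locants; isopropyl and hydroxyl cis on the ring)
Conditions: ketoreductase (panel hit selective for C8 and for the 7R,8R isomer), NADP+ (cat.), iPrOH (10% v/v), KH2PO4/K2HPO4 buffer pH 7.0, DMSO co-solvent, 30 °C
Reagents that add atoms: none
Why: Enzymatic dynamic reductive kinetic resolution of a 2-alkyl-1,3-diketone: C7 epimerises through the enol at neutral pH, the isolated C8 ketone is more readily reduced than the conjugated C6 ketone, and a ketoreductase chosen by screening should deliver hydride to one face of C8 of one C7 epimer only, setting C8 and C7 together.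

Step 7
Reactants: 12 vanillin (4-hydroxy-3-methoxybenzaldehyde)
Product: 13 4-{[tert-butyl(dimethyl)silyl]oxy}-3-methoxybenzaldehyde
Conditions: TBSCl, imidazole, CH2Cl2, 20 °C
Reagents that add atoms: tert-butyldimethylsilyl chloride, CC(C)(C)[Si](C)(C)Cl
Why: Imidazole-mediated silylation of a phenol, which masks the acidic OH that would otherwise quench the samarium catalyst in step 8.

Step 8
Reactants: 11 (2Z,6Z,9R,10R)-9-hydroxy-3,7-dimethyl-10-(propan-2-yl)cyclodeca-2,6-dien-1-one; 13 4-{[tert-butyl(dimethyl)silyl]oxy}-3-methoxybenzaldehyde
Product: 15 (1R,3Z,7Z,9R,10S)-9-hydroxy-3,7-dimethyl-10-(propan-2-yl)cyclodeca-3,7-dien-1-yl 4-{[tert-butyl(dimethyl)silyl]oxy}-3-methoxybenzoate (6R,7S,8R in target locants), via mixed hemiacetal 14 (not isolated)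
Conditions: SmI2 (0.3 equiv) added to a fivefold excess of the aldehyde in THF, −10 °C, dark, until the blue colour is discharged (trivalent samarium pinacolate formed from part of the aldehyde); then the hydroxy ketone, −10 °C; aq. NaHCO3 work-up
Reagents that add atoms: none
Why: Evans–Tishchenko reduction: SmI2 is a precatalyst that a small part of 13 oxidises to the trivalent samarium pinacolate, the C8 hydroxyl then adds to aldehyde 13 to give hemiacetal 14, and within a chelate in which trivalent samarium binds the hemiacetal oxygen and the C6 carbonyl the hemiacetal hydrogen is transferred intramolecularly to C6, so the new C6 carbinol should be 1,3-anti to O8 (6R) and the oxidised aldehyde remains as the ester on O8 without any separate differentiation of the two hydroxyls.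

Step 9
Reactants: 15 silyl-protected ester
Product: 16 (1R,3Z,7Z,9R,10S)-9-hydroxy-3,7-dimethyl-10-(propan-2-yl)cyclodeca-3,7-dien-1-yl 4-hydroxy-3-methoxybenzoate (target; 6R,7S,8R)
Conditions: Bu4NF, AcOH (1:1), THF, 0 °C
Reagents that add atoms: none
Why: Fluoride cleavage of an aryl silyl ether, which should be far faster than any reaction of the benzoate or the secondary alcohol; the AcOH buffer suppresses 1,3-acyl migration from O8 to O6.

Compound list
1 | (1Z,5Z)-1,5-dimethylcycloocta-1,5-diene | C/C1=C/CC/C(C)=C\CC1 | starting material
2 | (2Z,6Z)-3,7-dimethylcycloocta-2,6-dien-1-one | O=C1/C=C(C)\CC/C=C(C)\C1 | intermediate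
3 | lithium dienolate of 2, O–C6=C9 (not isolated) | [Li]O/C1=C/C(C)=C\CC/C(C)=C\1 | intermediate
4 | triethyl{[(1E,3Z,7Z)-3,7-dimethylcycloocta-1,3,7-trien-1-yl]oxy}silane (all ring alkenes cis) | CC[Si](CC)(CC)O/C1=C/C(C)=C\CC/C(C)=C\1 | intermediate
5 | 2-chloro-3-methylbutanoyl chloride (racemic) | CC(C)C(Cl)C(Cl)=O | starting material
6 | chloro(isopropyl)ketene, 2-chloro-3-methylbut-1-en-1-one (not isolated) | CC(C)C(Cl)=C=O | intermediate
7 | cis-fused 10-chloro-3,7-dimethyl-10-(propan-2-yl)-1-(triethylsilyloxy)bicyclo[6.2.0]deca-2,6-dien-9-one (racemic; C7 epimers, C7 left undefined) | CC[Si](CC)(CC)O[C@]12/C=C(C)\CC/C=C(C)\[C@H]1C(=O)C2(Cl)C(C)C | intermediate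
8 | cis-fused 3,7-dimethyl-10-(propan-2-yl)-1-(triethylsilyloxy)bicyclo[6.2.0]deca-2,6-dien-9-one (racemic; isopropyl cis to the siloxy group) | CC[Si](CC)(CC)O[C@]12/C=C(C)\CC/C=C(C)\[C@H]1C(=O)[C@@H]2C(C)C | intermediate
9 | tetrabutylammonium C6 alkoxide of desilylated 8 (not isolated) | CCCC[N+](CCCC)(CCCC)CCCC.[O-][C@]12/C=C(C)\CC/C=C(C)\[C@H]1C(=O)[C@@H]2C(C)C | intermediate
10 | (4Z,8Z)-5,9-dimethyl-2-(propan-2-yl)cyclodeca-4,8-diene-1,3-dione (racemic, C7 epimerising) | O=C1C/C(C)=C\CC/C(C)=C\C(=O)C1C(C)C | intermediate
11 | (2Z,6Z,9R,10R)-9-hydroxy-3,7-dimethyl-10-(propan-2-yl)cyclodeca-2,6-dien-1-one | O[C@@H]1C/C(C)=C\CC/C(C)=C\C(=O)[C@@H]1C(C)C | intermediate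
12 | vanillin | COc1cc(C=O)ccc1O | starting material
13 | 4-{[tert-butyl(dimethyl)silyl]oxy}-3-methoxybenzaldehyde | COc1cc(C=O)ccc1O[Si](C)(C)C(C)(C)C | intermediate
14 | hemiacetal of 11 (O8) with 13, hemiacetal carbon undefined (not isolated) | COc1cc(C(O)O[C@@H]2C/C(C)=C\CC/C(C)=C\C(=O)[C@@H]2C(C)C)ccc1O[Si](C)(C)C(C)(C)C | intermediate
15 | (1R,3Z,7Z,9R,10S)-9-hydroxy-3,7-dimethyl-10-(propan-2-yl)cyclodeca-3,7-dien-1-yl 4-{[tert-butyl(dimethyl)silyl]oxy}-3-methoxybenzoate | COc1cc(C(=O)O[C@@H]2C/C(C)=C\CC/C(C)=C\[C@@H](O)[C@@H]2C(C)C)ccc1O[Si](C)(C)C(C)(C)C | intermediate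
16 | (1R,3Z,7Z,9R,10S)-9-hydroxy-3,7-dimethyl-10-(propan-2-yl)cyclodeca-3,7-dien-1-yl 4-hydroxy-3-methoxybenzoate | COc1cc(C(=O)O[C@@H]2C/C(C)=C\CC/C(C)=C\[C@@H](O)[C@@H]2C(C)C)ccc1O | target

Total step count: 9. Longest linear sequence: 8 (steps 1–6, 8, 9); step 7 is a one-step side branch.

Steps most likely to fail

Step 3. The hindered ketene, which is prone to oligomerise, may be captured too slowly by the twisted trienol ether, or the zwitterion may lose silicon and end as C-acylated material instead of closing the four-membered ring. The fallback sets out from 4 and returns at 10; it leaves the isopropyl group out of the cycloaddition and adds it last. Dichloroketene (Cl2CHCOCl, Et3N, pentane), the most reactive partner for silyl enol ethers, should give the cis-fused 7,7-dichloro adduct F1. Zn/AcOH should remove both chlorines to give the C7-unsubstituted siloxycyclobutanone F2. Buffered fluoride, as in step 5, should open this to the C7-unsubstituted ten-membered dione F3. Proline-catalysed Knoevenagel condensation of F3 with acetone in the presence of Hantzsch ester should reduce the isopropylidene dione F4 as it forms (reductive alkylation), which gives 10.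

Step 6. The enzyme may not accept the ten-membered dione, may reduce the C6 carbonyl or give the 7,8-trans diastereomer, or C7 may epimerise too slowly for the resolution to be dynamic. The fallback sets out from 10 and returns at 11; it gives up catalyst control in favour of resolution. NaBH4 (MeOH–CH2Cl2, −78 °C) should reduce the non-conjugated C8 ketone in preference to the enone. After chromatographic removal of the 7,8-trans isomer this gives the racemic 7,8-cis hydroxy ketone F5, and preparative chromatography on a chiral stationary phase then gives 11.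

Step 8. Hemiacetal formation with the electron-rich aldehyde and the hydride shift inside the medium ring may be slow, so that retro-aldol opening or dehydration of the beta-hydroxy ketone takes over. The fallback sets out from 11 and 13 and returns at 15; it separates acylation from reduction. Pinnick oxidation of 13 (NaClO2, NaH2PO4, 2-methylbut-2-ene, tBuOH–H2O) should give the silyloxy benzoic acid F6. Carbodiimide esterification of 11 with F6 (EDC, DMAP, CH2Cl2, 0 °C) should give the C8-acylated keto ester F7. CBS reduction of the C6 enone carbonyl (2-methyl-CBS-oxazaborolidine, catecholborane, −78 °C, catalyst enantiomer chosen for 6R) should then give 15 under reagent control.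

Further compounds
F1 | step 3 | cis-fused 10,10-dichloro-3,7-dimethyl-1-(triethylsilyloxy)bicyclo[6.2.0]deca-2,6-dien-9-one (racemic) | CC[Si](CC)(CC)O[C@]12/C=C(C)\CC/C=C(C)\[C@H]1C(=O)C2(Cl)Cl
F2 | step 3 | cis-fused 3,7-dimethyl-1-(triethylsilyloxy)bicyclo[6.2.0]deca-2,6-dien-9-one (racemic) | CC[Si](CC)(CC)O[C@]12/C=C(C)\CC/C=C(C)\[C@H]1C(=O)C2
F3 | step 3 | (4Z,8Z)-5,9-dimethylcyclodeca-4,8-diene-1,3-dione | O=C1C/C(C)=C\CC/C(C)=C\C(=O)C1
F4 | step 3 | (4Z,8Z)-5,9-dimethyl-2-(propan-2-ylidene)cyclodeca-4,8-diene-1,3-dione | CC(C)=C1C(=O)C/C(C)=C\CC/C(C)=C\C1=O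
F5 | step 6 | racemic 7,8-cis hydroxy ketone, i.e. 11 with its mirror image; SMILES of the (9S,10S) enantiomer | O[C@H]1C/C(C)=C\CC/C(C)=C\C(=O)[C@H]1C(C)C
F6 | step 8 | 4-{[tert-butyl(dimethyl)silyl]oxy}-3-methoxybenzoic acid | COc1cc(C(=O)O)ccc1O[Si](C)(C)C(C)(C)C
F7 | step 8 | (1R,3Z,7Z,10R)-3,7-dimethyl-9-oxo-10-(propan-2-yl)cyclodeca-3,7-dien-1-yl 4-{[tert-butyl(dimethyl)silyl]oxy}-3-methoxybenzoate | COc1cc(C(=O)O[C@@H]2C/C(C)=C\CC/C(C)=C\C(=O)[C@@H]2C(C)C)ccc1O[Si](C)(C)C(C)(C)C
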